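The vessel is closed, stirred and held at one temperature. Each flask gets the same Z and J with a different charge of L, and what counts is the Q standing at the end.

| flask | L | Z | J | remark | time |
|---|---|---|---|---|---|
| gamma | 0.063 M | 0.13 M | 0.13 M | run made earlier |  |
| theta | 0.77 M | 0.13 M | 0.13 M | run made earlier |  |
| alder | 0.12 M | 0.130 M | 0.130 M |  | 6.0 h |
| birch | 0.40 M | 0.130 M | 0.130 M |  | 6.0 h |
| cedar | 1.2 M | 0.130 M | 0.130 M |  | 6.0 h |

- gamma (time / h: Q / %, L / %): 0.833: 21.3, 45.6; 2.00: 27.4, 22.8; 4.00: 30.1, 9.5; 6.00: 31.7, 5.4
- theta (time / h: Q / %, L / %): 0.500: 8.7, 73.8; 1.00: 10.9, 68.3; 2.50: 8.4, 63.5; 6.00: 3.3, 59.1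

(each reading ± 0.5 percentage points)

- [Q] at the end for alder, birch, cedar, in this order
- how that number moves from the first to the last of them (rises, then falls / rises all the way / falls, then rises / hardly changes / falls all the way)

- "hardly changes" means that all values lie within two and a half points (for a concentration: within two and a half percent of the largest)

Late in theta, between 2.50 h and 6.00 h, Q drops by 5.1 percentage points while L drops by 4.4 points, so the loss of Q looks tied to L, about one for one. The objection is that Q might simply fall apart by itself. Theta's pace is 0.267 h⁻¹, and at that pace gamma's Q would shrink to 34.4% of its value between 2.00 h and 6.00 h. Gamma's Q instead climbs from 27.4% to 31.7% as its L dwindles, so the objection falls.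

Dividing theta's pace by its mean c_L gives 0.566 M⁻¹ h⁻¹, the wear constant: the rate at which Q is lost for each mole per litre of L present. While c_L stays flat the loss is pseudo-first-order, with a half-life of ln(2) over the wear constant times c_L. This is a reading, and a scatter of 0.5 points on 3.3% is 15.2% of that reading.

Next comes what reaches the wear. At the end of gamma, Q over the L used reads 0.335, a third, and theta at 1.00 h shows 0.344. Theta had used 0.244 M of L by then. Taking that same amount for birch and cedar gives 0.0818 M of Q at that hour, worn for the remaining hours at the c_L left over. My reckoning gives 0.0526 M for birch and 0.00548 M for cedar. Alder, reckoned as if its L were used up and its Q unworn, gets 0.0402 M. The objection here is that birch is charged with less L than theta and need not have used that amount by that hour, so this is rough, but in this reckoning birch stands above alder and cedar, and the row rises, then falls.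

The forecast, with its “Q is then destroyed in a step needing L”, gives 0.041 M, 0.07 M and 0.005 M, rises, then falls, higher than mine at birch.

Alder, birch and cedar end at 0.0345 M, 0.0543 M and 0.00790 M, so the row rises, then falls.

    L + Q → D (k = 0.562 M⁻¹ h⁻¹)
    L + Z → Q (k = 4.10 M⁻¹ h⁻¹)
    L + J → G (k = 5.52 M⁻¹ h⁻¹)
    J + Z → E (k = 2.70 M⁻¹ h⁻¹)
    Z ⇌ X (K = 4.80, k = 0.458 h⁻¹)

Cedar still holds 70.4% of its L at 6.00 h, which with the wear constant gives Q a half-life by wear of 1.45 h at that c_L, shorter than the 6.0 h of the run, and cedar's Q fell from 2.39% at 3.00 h to 0.659% at 6.00 h. Birch holds 37.9% of its L at 6.00 h, which gives a half-life by wear of 8.09 h at that c_L, longer than the run, and birch's Q went from 16.3% at 3.00 h to 13.6% at 6.00 h.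

(The data are calculated for substances that don't exist.)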